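The slowness at the end of the delta run caught my eye first: between 6.2 min and 9.3 min target gained just 4.48 mM min⁻¹, with substrate and coupling partner both still present.

| flask | substrate | coupling partner | time |
|---|---|---|---|
| delta | 300 mM | 450 mM |  |
| zeta | 150 mM | 300 mM |  |
| gamma | 600 mM | 450 mM |  |
| epsilon | 300 mM | 230 mM |  |
| theta | 300 mM | 450 mM | 56 min |

| run | time / min | [target] / mM |
|---|---|---|
| delta run | 1.6 | 77.5 |
| delta run | 3.1 | 119.7 |
| delta run | 4.7 | 150.6 |
| delta run | 6.2 | 166.5 |
| delta run | 7.8 | 174.1 |
| delta run | 9.3 | 180.4 |
| zeta run | 1.6 | 26.1 |
| zeta run | 3.1 | 42.4 |
| zeta run | 4.7 | 58.4 |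
| zeta run | 6.2 | 67.1 |
| zeta run | 7.8 | 72.9 |
| zeta run | 9.3 | 75.6 |
| gamma run | 1.6 | 146.2 |
| gamma run | 3.1 | 202.6 |
| gamma run | 4.7 | 243.1 |
| gamma run | 6.2 | 258.5 |
| gamma run | 7.8 | 268.4 |
| gamma run | 9.3 | 278.8 |
| epsilon run | 1.6 | 34.4 |
| epsilon run | 3.1 | 56.0 |
| epsilon run | 4.7 | 78.3 |
| epsilon run | 6.2 | 84.1 |
| epsilon run | 7.8 | 96.1 |
| epsilon run | 9.3 | 99.7 |

(readings scatter by 2 mM)

- the power of [substrate] that the first rate follows, about the charge of the delta run; measure it at two percent of substrate made into target (one fixed amount of target, the same in the runs compared)
- the power of [coupling partner] that the first rate follows, about the charge of the delta run; measure it at two percent of substrate made into target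
- target in the theta run at 56 min, as a share of the substrate charged

- Overall: substrate + coupling partner -> target.
- Constant volume, constant temperature.
- What is held in complexes is read along with the free species.
- "The second partner" is coupling partner.
- An order is taken over about fifteen percent of the charge, up and down.

I began with the first readings. Gamma, with 2.00 times the substrate of delta, gave 1.89 times the target, so I took the first power in substrate. Epsilon against delta gave a power of 1.21 in coupling partner.

Next I asked what delta should still be making late on. Its first interval ran at 48.4 mM min⁻¹, around a mean of 261 mM substrate and 411 mM partner. Around the late mean of 173 mM target, I reckoned these at 127 mM and 277 mM, counting the target read as what had been used. The power law then gives 14.5 mM min⁻¹, faster than the gain seen.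

I read the gap as first-order loss of target, with a constant of 0.0578 min⁻¹. Integrated, such a loss multiplies target by exp(−constant × time).

The theta run has the charge of delta, and substrate is its limiting reagent. Its asked time lies beyond the last reading by the unwatched stretch, 46.7 min. Counting the whole charge as made by the last reading, I committed to 6.71 % of the substrate charged.

The forecast gave 1, 1.2 and 63 %, saying “delta should sit near 188 mM at 56 min, about 63%”. The flask gave 1.0, 1.3 and 26.6 %, which is more than my number.

    2 coupling partner ⇌ reagent dimer, settled at all times (2.910 L mol⁻¹)
    substrate + reagent dimer → target + coupling partner (1.836 L mol⁻¹ min⁻¹)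
    target → decomposed product (0.02820 min⁻¹)

The weak link in my chain was the loss constant, which rested on a late making rate carried over from the first interval by the power law, so I reforged it with the scheme's constant for target turning into decomposed product, 0.0282 min⁻¹. Over the unwatched stretch of 46.7 min, that constant leaves 26.8 % of target. The simulated theta run without this step holds 98.4 %, against 26.6 % with it, so this decomposition is the main reason for the low value. Multiplying that simulated 98.4 % by the surviving share gives 26.4 % of the substrate charged.

The earlier runs and the new flask are calculated on assumed constants; noise was put on by code.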